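## Retrosynthetic overview

1. Dactylopyranoid (16) ⇒ open-chain tertiary alcohol 15 by cutting C–O and C–Br of the tetrahydropyran; this ring is formed last, by a catalyst-controlled 6-endo bromoetherification.
2. 15 ⇒ bicyclic bromide 6 (as its Grignard reagent) + (S,E)-8-chlorolinalool 12, joined by a Cu-catalysed sp3–allyl coupling.
3. 6 ⇒ 2,5-dimethylfuran (1) + methyl (E)-crotonate (2); a chiral-counteranion (silylium–IDPi) endo Diels–Alder reaction forms the 7-oxabicyclo[2.2.1]heptane first and sets its four stereocentres.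
4. 12 ⇒ geraniol (7): Sharpless epoxidation and reductive epoxide opening set the vinyl carbinol centre, then SeO2 oxidation and chlorination of the (E)-methyl group.
5. Ring order: oxabicycle (step 1), tetrahydropyran (step 9).

Assumption: the sense of induction of the two organocatalysts on these untested substrates cannot be stated in advance; "cat A" and "cat B" stand for whichever antipode gives the drawn product.

- cat A: a confined BINOL-derived N,N′-bis(triflyl) imidodiphosphorimidate (IDPi) Brønsted acid, converted in the flask into its silylium ion pair by methallyltrimethylsilane.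
- cat B: a 3,3′-bis(2,4,6-triisopropylphenyl)-BINOL-derived N-aryl thiophosphoramide (P=S Lewis base with an N–H donor).

## Route

Step 1
Reactants: 1 2,5-dimethylfuran; 2 methyl (E)-but-2-enoate
Product: 4 [(1R,2S,3R,4S)-1,3,4-trimethyl-7-oxabicyclo[2.2.1]hept-5-en-2-yl]methanol, via cycloadduct ester 3 (not isolated)
Conditions: cat A (3 mol%), methallyl-SiMe3 (10 mol%), 1 (3 equiv), PhMe, −80 °C; then DIBAL-H (3.5 equiv), −80 → 0 °C; Rochelle salt
Reagents that add atoms: none
Why: Proposed new method: the silylium–IDPi ion pair O-silylates 2 to a strongly electrophilic silyloxycarbenium held inside the chiral anion, which should undergo an asynchronous endo [4+2] with the electron-rich furan at −80 °C, where the normally reversible furan cycloaddition is exergonic (ester endo and anti to the oxygen bridge, β-methyl exo, one dienophile face shielded, so C1, C2, C3 and C4 are set together), and DIBAL-H reduces the ester before warming so that retro-cycloaddition is shut off; closest known reaction type: silylium/IDPi-catalysed asymmetric Diels–Alder reactions of α,β-unsaturated methyl esters with cyclopentadiene, and low-temperature Lewis-acid-catalysed Diels–Alder reactions of 2,5-dimethylfuran with acrolein.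

Step 2
Reactants: 4 [(1R,2S,3R,4S)-1,3,4-trimethyl-7-oxabicyclo[2.2.1]hept-5-en-2-yl]methanol
Product: 5 [(1R,2S,3R,4S)-1,3,4-trimethyl-7-oxabicyclo[2.2.1]heptan-2-yl]methanol
Conditions: H2 (1 atm), 5% Pd/C, K2CO3 (cat.), EtOAc, 0 °C → rt
Reagents that add atoms: none
Why: Heterogeneous hydrogenation of the strained oxanorbornene alkene is fast, creates no stereocentre and removes any chance of retro-Diels–Alder fragmentation.

Step 3
Reactants: 5 [(1R,2S,3R,4S)-1,3,4-trimethyl-7-oxabicyclo[2.2.1]heptan-2-yl]methanol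
Product: 6 (1R,2R,3R,4S)-2-(bromomethyl)-1,3,4-trimethyl-7-oxabicyclo[2.2.1]heptane
Conditions: CBr4, PPh3, 2,6-lutidine (cat.), CH2Cl2, 0 °C → rt
Reagents that add atoms: carbon tetrabromide, BrC(Br)(Br)Br
Why: Appel reaction; bromide displaces the alkoxyphosphonium by SN2 at the primary carbon under neutral conditions, so the acid-sensitive bridged ether and the four stereocentres are untouched.

Step 4
Reactants: 7 geraniol
Product: 8 (2S,3S)-2,3-epoxygeraniol
Conditions: Ti(OiPr)4 (5 mol%), L-(+)-diethyl tartrate (7.5 mol%), t-BuOOH, 4 Å MS, CH2Cl2, −20 °C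
Reagents that add atoms: tert-butyl hydroperoxide, CC(C)(C)OO
Why: Sharpless asymmetric epoxidation; the Ti–tartrate catalyst epoxidises only the allylic-alcohol alkene and with L-(+)-DET gives the (2S,3S)-epoxide, which fixes the later vinyl carbinol centre as S.

Step 5
Reactants: 8 (2S,3S)-2,3-epoxygeraniol
Product: 10 (S)-linalool, via epoxy iodide 9 (not isolated)
Conditions: PPh3, imidazole, I2, THF, 0 °C; then Zn dust, EtOH, 50 °C (same flask)
Reagents that add atoms: none
Why: Garegg-type iodination (SN2 at the primary carbinol) followed by zinc insertion and β-elimination (reductive epoxide opening) breaks only the C2–O bond, so the C3–O stereocentre is retained and the vinyl carbinol results.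

Step 6
Reactants: 10 (S)-linalool
Product: 11 (2E,6S)-2,6-dimethylocta-2,7-diene-1,6-diol
Conditions: SeO2 (0.4 equiv), t-BuOOH (3 equiv), salicylic acid (10 mol%), CH2Cl2, rt; then NaBH4, MeOH, 0 °C (returns over-oxidised enal to 11)
Reagents that add atoms: selenium dioxide, O=[Se]=O (catalytic oxygen carrier); tert-butyl hydroperoxide, CC(C)(C)OO (terminal oxidant)
Why: SeO2 allylic oxidation (ene reaction then [2,3]-sigmatropic shift) is selective for the (E)-methyl group of the trisubstituted alkene and gives the (E)-allylic alcohol; the vinyl carbinol has no allylic hydrogen and is not attacked.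

Step 7
Reactants: 11 (2E,6S)-2,6-dimethylocta-2,7-diene-1,6-diol
Product: 12 (3S,6E)-8-chloro-3,7-dimethylocta-1,6-dien-3-ol
Conditions: NCS, Me2S, CH2Cl2, −20 → 0 °C
Reagents that add atoms: N-chlorosuccinimide, O=C1CCC(=O)N1Cl
Why: Corey–Kim chlorination converts only the primary allylic alcohol (alkoxysulfonium salt, SN2 by chloride) and leaves the hindered tertiary alcohol, the alkene geometry and C3 unchanged.

Step 8
Reactants: 6 (1R,2R,3R,4S)-2-(bromomethyl)-1,3,4-trimethyl-7-oxabicyclo[2.2.1]heptane; 12 (3S,6E)-8-chloro-3,7-dimethylocta-1,6-dien-3-ol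
Product: 15 (3S,6E)-3,7-dimethyl-9-[(1R,2R,3R,4S)-1,3,4-trimethyl-7-oxabicyclo[2.2.1]heptan-2-yl]nona-1,6-dien-3-ol, via Grignard reagent 13 (not isolated), via magnesium alkoxide 14 (not isolated)
Conditions: 6, Mg, THF, 45 °C; separately 12, MeMgCl (1.0 equiv), THF, −40 °C; combine, Li2CuCl4 (5 mol%), −40 → 0 °C; aq NH4Cl
Reagents that add atoms: none
Why: Kochi-type Cu-catalysed Grignard–allylic halide coupling goes by SN2 (α) attack at the primary allylic carbon with retention of the (E)-alkene, the tertiary alcohol being masked as its magnesium alkoxide; no stereocentre is touched.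

Step 9
Reactants: 15 (3S,6E)-3,7-dimethyl-9-[(1R,2R,3R,4S)-1,3,4-trimethyl-7-oxabicyclo[2.2.1]heptan-2-yl]nona-1,6-dien-3-ol
Product: 16 dactylopyranoid
Conditions: NBS (1.1 equiv), cat B (10 mol%), PhMe/CH2Cl2, −78 → −40 °C
Reagents that add atoms: N-bromosuccinimide, O=C1CCC(=O)N1Br
Why: Proposed new method: the thiophosphoramide sulfur takes Br+ from NBS and the chiral scaffold, hydrogen-bonded to the tertiary hydroxyl, delivers it to the Re face of C6 of the more electron-rich trisubstituted alkene, after which the tethered oxygen opens the bromonium anti at the tertiary carbon (6-endo, Markovnikov), so the CHBr centre (R) and the adjacent ether carbon (S) come from catalyst-controlled face selection plus stereospecific anti addition to the (E)-alkene while the vinyl carbinol centre is carried through; closest known reaction type: chiral Lewis base/Brønsted acid-catalysed enantioselective bromocycloetherification of alkenols, catalytic asymmetric bromonium-initiated polyene cyclisation of trialkyl-substituted alkenes, and stoichiometric TBCO bromoetherification of tertiary alcohols to 3-bromotetrahydropyrans.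

## Compound list

1 | 2,5-dimethylfuran | Cc1ccc(C)o1 | starting material
2 | methyl (E)-but-2-enoate (methyl crotonate) | C/C=C/C(=O)OC | starting material
3 | methyl (1R,2R,3R,4S)-1,3,4-trimethyl-7-oxabicyclo[2.2.1]hept-5-ene-2-carboxylate (2-endo ester, 3-exo methyl) | COC(=O)[C@@H]1[C@@H](C)[C@]2(C)C=C[C@@]1(C)O2 | intermediate (not isolated)
4 | [(1R,2S,3R,4S)-1,3,4-trimethyl-7-oxabicyclo[2.2.1]hept-5-en-2-yl]methanol | OC[C@@H]1[C@@H](C)[C@]2(C)C=C[C@@]1(C)O2 | intermediate
5 | [(1R,2S,3R,4S)-1,3,4-trimethyl-7-oxabicyclo[2.2.1]heptan-2-yl]methanol | OC[C@@H]1[C@@H](C)[C@]2(C)CC[C@@]1(C)O2 | intermediate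
6 | (1R,2R,3R,4S)-2-(bromomethyl)-1,3,4-trimethyl-7-oxabicyclo[2.2.1]heptane | BrC[C@@H]1[C@@H](C)[C@]2(C)CC[C@@]1(C)O2 | intermediate
7 | geraniol, (2E)-3,7-dimethylocta-2,6-dien-1-ol | CC(C)=CCC/C(C)=C/CO | starting material
8 | (2S,3S)-2,3-epoxygeraniol, [(2S,3S)-3-methyl-3-(4-methylpent-3-en-1-yl)oxiran-2-yl]methanol | OC[C@@H]1O[C@@]1(C)CCC=C(C)C | intermediate
9 | (2S,3R)-3-(iodomethyl)-2-methyl-2-(4-methylpent-3-en-1-yl)oxirane | IC[C@@H]1O[C@@]1(C)CCC=C(C)C | intermediate (not isolated)
10 | (S)-linalool, (3S)-3,7-dimethylocta-1,6-dien-3-ol | C=C[C@](O)(C)CCC=C(C)C | intermediate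
11 | (2E,6S)-2,6-dimethylocta-2,7-diene-1,6-diol | C=C[C@](O)(C)CC/C=C(\C)CO | intermediate
12 | (3S,6E)-8-chloro-3,7-dimethylocta-1,6-dien-3-ol | C=C[C@](O)(C)CC/C=C(\C)CCl | intermediate
13 | {[(1R,2R,3R,4S)-1,3,4-trimethyl-7-oxabicyclo[2.2.1]heptan-2-yl]methyl}magnesium bromide | Br[Mg]C[C@@H]1[C@@H](C)[C@]2(C)CC[C@@]1(C)O2 | intermediate (not isolated)
14 | chloromagnesium (3S,6E)-8-chloro-3,7-dimethylocta-1,6-dien-3-olate | C=C[C@](O[Mg]Cl)(C)CC/C=C(\C)CCl | intermediate (not isolated)
15 | (3S,6E)-3,7-dimethyl-9-[(1R,2R,3R,4S)-1,3,4-trimethyl-7-oxabicyclo[2.2.1]heptan-2-yl]nona-1,6-dien-3-ol | C=C[C@](O)(C)CC/C=C(\C)CC[C@@H]1[C@@H](C)[C@]2(C)CC[C@@]1(C)O2 | intermediate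
16 | dactylopyranoid, (2S,3R,6S)-3-bromo-6-ethenyl-2,6-dimethyl-2-{2-[(1R,2R,3R,4S)-1,3,4-trimethyl-7-oxabicyclo[2.2.1]heptan-2-yl]ethyl}oxane | C=C[C@]1(C)CC[C@@H](Br)[C@](C)(CC[C@@H]2[C@@H](C)[C@]3(C)CC[C@@]2(C)O3)O1 | target

## Count and risks

Total step count: 9. Longest linear sequence: 6 steps (7 → 8 → 10 → 11 → 12 → 15 → 16; steps 4–9).

**Step 1 (proposed new cycloaddition).** Risks are an unfavourable equilibrium, exo or Friedel–Crafts products, and low ee. The fallback uses only known chemistry, sets out from 1 and comes back to the route at 5. 2,5-Dimethylfuran 1 and maleic anhydride in ether give the exo meso anhydride F1. Hydrogenation (H2, Pd/C) gives the saturated meso anhydride F2. Cinchona-alkaloid-catalysed desymmetrising methanolysis ((DHQ)2AQN or its pseudo-enantiomer, MeOH, Et2O, −20 °C) sets the absolute configuration and gives the cis hemiester F3. NaOMe in MeOH epimerises the ester-bearing carbon to give the trans hemiester F4 (ester endo, acid exo). BH3·SMe2 reduces only the acid to give the hydroxy ester F5. TsCl/pyridine gives the tosylate F6. LiAlH4 then reduces the tosylate to the exo methyl group and the ester to the carbinol, which is 5. This replaces steps 1 and 2 by seven steps.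

**Step 8 (fragment coupling).** Risks are SN2′ attack, intramolecular attack of the alkoxide on the allylic chloride, and Wurtz coupling. The fallback sets out from 12 (with 6) and comes back at 15. Chloride 12 and PhSO2Na in DMF give the allylic sulfone F7. Its dianion (n-BuLi, 2.1 equiv, THF/DMPU, −78 °C) is alkylated by 6 to give the coupled sulfone F8 as a mixture of epimers at the sulfonyl carbon. Pd(dppp)Cl2/LiBHEt3 reductive desulfonylation, which keeps the position and (E)-geometry of the trisubstituted alkene, gives 15.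

**Step 9 (proposed new catalyst-controlled bromoetherification).** Risks are low face selectivity, 5-exo closure to a tetrahydrofuran, and bromination of the vinyl group. The fallback sets out from 15 and comes back at 16. Stoichiometric TBCO in MeNO2 is the known substrate-controlled closure of tertiary alcohols onto trisubstituted alkenes. It is expected to give 16 together with the bromotetrahydropyran epimeric at both the CHBr carbon and the adjacent ether carbon F9 in roughly equal amounts. The two are separated by HPLC, so stereocontrol at these two centres is given up for a separation.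

Further compounds
F1 | step 1 | exo meso cycloadduct of 1 and maleic anhydride, 4,7-dimethyl-3a,4,7,7a-tetrahydro-4,7-epoxyisobenzofuran-1,3-dione | O=C1OC(=O)[C@H]2[C@@H]1[C@]3(C)C=C[C@@]2(C)O3
F2 | step 1 | saturated exo meso anhydride, 4,7-dimethylhexahydro-4,7-epoxyisobenzofuran-1,3-dione | O=C1OC(=O)[C@H]2[C@@H]1[C@]3(C)CC[C@@]2(C)O3
F3 | step 1 | cis hemiester, 2-exo-methoxycarbonyl-1,4-dimethyl-7-oxabicyclo[2.2.1]heptane-3-exo-carboxylic acid (bridgeheads as in 5) | COC(=O)[C@H]1[C@@H](C(=O)O)[C@]2(C)CC[C@@]1(C)O2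
F4 | step 1 | trans hemiester, 2-endo-methoxycarbonyl-1,4-dimethyl-7-oxabicyclo[2.2.1]heptane-3-exo-carboxylic acid | COC(=O)[C@@H]1[C@@H](C(=O)O)[C@]2(C)CC[C@@]1(C)O2
F5 | step 1 | hydroxy ester, methyl 3-exo-(hydroxymethyl)-1,4-dimethyl-7-oxabicyclo[2.2.1]heptane-2-endo-carboxylate | COC(=O)[C@@H]1[C@@H](CO)[C@]2(C)CC[C@@]1(C)O2
F6 | step 1 | tosylate, methyl 1,4-dimethyl-3-exo-(tosyloxymethyl)-7-oxabicyclo[2.2.1]heptane-2-endo-carboxylate | COC(=O)[C@@H]1[C@@H](COS(=O)(=O)c3ccc(C)cc3)[C@]2(C)CC[C@@]1(C)O2
F7 | step 8 | allylic sulfone, (3S,6E)-3,7-dimethyl-8-(phenylsulfonyl)octa-1,6-dien-3-ol | C=C[C@](O)(C)CC/C=C(\C)CS(=O)(=O)c1ccccc1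
F8 | step 8 | coupled sulfone, (3S,6E)-3,7-dimethyl-8-(phenylsulfonyl)-9-[(1R,2R,3R,4S)-1,3,4-trimethyl-7-oxabicyclo[2.2.1]heptan-2-yl]nona-1,6-dien-3-ol (C8 epimers) | C=C[C@](O)(C)CC/C=C(\C)C(C[C@@H]1[C@@H](C)[C@]2(C)CC[C@@]1(C)O2)S(=O)(=O)c1ccccc1
F9 | step 9 | (2R,3S,6S)-diastereomer of 16 (epimeric at both the CHBr and the adjacent ether carbon) | C=C[C@]1(C)CC[C@H](Br)[C@@](C)(CC[C@@H]2[C@@H](C)[C@]3(C)CC[C@@]2(C)O3)O1
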